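The route cuts the C3–C4 bond of the tridecyl chain (C1 = benzylic CH2, C2 = acetoxy carbon, C13 = CH2OH). The key step exploits the oxygen on C2 and the adjacent unbranched methylene C3: C2, C3 and that oxygen are held in the oxirane ring of an (S)-arylmethyl oxirane built from (S)-epichlorohydrin. A copper-catalysed C10 Grignard reagent opens the ring at C3, which joins the two halves, leaves the C2 configuration untouched and frees the C2 alkoxide, acetylated in the same flask. The precursors are a benzyl-protected aryl epoxide and benzyl 10-bromodecyl ether; one hydrogenolysis then releases the phenol and the primary alcohol.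

Key step: step 5

Remark: the C2 stereocentre of the target is (R); compounds 1, 3 and 7 are assumed to be commercially available.

Step 1
Reactants: 1 3-bromo-5-methoxyphenol
Product: 2 1-(benzyloxy)-3-bromo-5-methoxybenzene
Conditions: BnBr, K2CO3, DMF, rt
Reagents that add atoms: benzyl bromide, BrCc1ccccc1
Why: Williamson ether synthesis (SN2 of the phenoxide on benzyl bromide) should mask the acidic phenol for the two organomagnesium steps.

Step 2
Reactants: 2 1-(benzyloxy)-3-bromo-5-methoxybenzene; 3 (S)-epichlorohydrin
Product: 5 (S)-1-[3-(benzyloxy)-5-methoxyphenyl]-3-chloropropan-2-ol, via aryl Grignard reagent 4 (not isolated)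
Conditions: Mg, THF, reflux; then 3, CuI (10 mol %), THF, −40 → 0 °C; aq NH4Cl
Reagents that add atoms: none
Why: In this copper-catalysed Grignard opening of an epoxide the aryl cuprate should attack the unsubstituted oxirane carbon rather than the C–Cl carbon at low temperature, so the stereocentre, to which no bond is broken, is carried into the (S)-chlorohydrin.

Step 3
Reactants: 5 (S)-1-[3-(benzyloxy)-5-methoxyphenyl]-3-chloropropan-2-ol
Product: 6 (S)-2-[3-(benzyloxy)-5-methoxybenzyl]oxirane
Conditions: NaOH (powdered), Et2O, rt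
Reagents that add atoms: none
Why: Intramolecular Williamson etherification (3-exo-tet displacement of chloride by the alkoxide) should close the terminal epoxide without touching the stereocentre, which stays (S).

Step 4
Reactants: 7 10-bromodecan-1-ol
Product: 8 benzyl 10-bromodecyl ether
Conditions: BnOC(=NH)CCl3, TfOH (cat.), cyclohexane/CH2Cl2, rt
Reagents that add atoms: benzyl 2,2,2-trichloroacetimidate, N=C(OCc1ccccc1)C(Cl)(Cl)Cl
Why: Acid-catalysed O-benzylation with a trichloroacetimidate should protect the primary alcohol without base, so the alkoxide cannot displace the bromide of another molecule.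

Step 5
Reactants: 8 benzyl 10-bromodecyl ether; 6 (S)-2-[3-(benzyloxy)-5-methoxybenzyl]oxirane
Product: 11 (R)-13-(benzyloxy)-1-[3-(benzyloxy)-5-methoxyphenyl]tridecan-2-yl acetate, via alkyl Grignard reagent 9 (not isolated), via bromomagnesium alkoxide 10 (not isolated)
Conditions: 8, Mg, THF, 45 °C; then 6, CuI (10 mol %), THF, −30 → 0 °C; then Ac2O, DMAP (cat.), 0 °C → rt; aq NH4Cl
Reagents that add atoms: acetic anhydride, CC(=O)OC(C)=O
Why: Magnesium inserts into the C–Br bond of 8, transmetalation to copper gives an alkylcuprate that attacks the unsubstituted ring carbon (C3) of oxirane 6 in an SN2 ring opening to form C3–C4 and the C2 magnesium alkoxide 10, which acetic anhydride/DMAP acylates in the flask to 11. The closest known reaction type is the copper-catalysed alkylation of monosubstituted epoxides by primary alkyl Grignard reagents, with the aqueous quench replaced by the known acylation of a magnesium alkoxide. No ring is closed; the oxirane ring is opened. No new stereocentre is created: C2 comes from (S)-epichlorohydrin and keeps its spatial arrangement because no bond to it is broken, the descriptor changing from S to R only through the CIP priorities. The step needs attack at the CH2 terminus rather than the substituted carbon, and C–C formation rather than bromohydrin formation; the first should be secured by the monosubstituted oxirane and the soft cuprate, the second by catalytic copper at low temperature. The benzyl and methyl ethers are inert to the organometallics, and excess Grignard reagent is consumed by the anhydride.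

Step 6
Reactants: 11 (R)-13-(benzyloxy)-1-[3-(benzyloxy)-5-methoxyphenyl]tridecan-2-yl acetate
Product: 12 (R)-13-hydroxy-1-(3-hydroxy-5-methoxyphenyl)tridecan-2-yl acetate
Conditions: H2 (1 atm), Pd(OH)2/C, EtOAc, rt
Reagents that add atoms: none
Why: Catalytic hydrogenolysis should cleave the aryl and the alkyl benzyl ether in one operation, while the homobenzylic (not benzylic) acetate, the methyl ether and the stereocentre are not affected.

Compound list
1 | 3-bromo-5-methoxyphenol | COc1cc(O)cc(Br)c1 | starting material
2 | 1-(benzyloxy)-3-bromo-5-methoxybenzene | COc1cc(OCc2ccccc2)cc(Br)c1 | intermediate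
3 | (S)-epichlorohydrin, (S)-2-(chloromethyl)oxirane | ClC[C@@H]1CO1 | starting material
4 | [3-(benzyloxy)-5-methoxyphenyl]magnesium bromide | COc1cc(OCc2ccccc2)cc([Mg]Br)c1 | intermediate
5 | (S)-1-[3-(benzyloxy)-5-methoxyphenyl]-3-chloropropan-2-ol | COc1cc(OCc2ccccc2)cc(C[C@H](O)CCl)c1 | intermediate
6 | (S)-2-[3-(benzyloxy)-5-methoxybenzyl]oxirane | COc1cc(OCc2ccccc2)cc(C[C@@H]3OC3)c1 | intermediate
7 | 10-bromodecan-1-ol | OCCCCCCCCCCBr | starting material
8 | benzyl 10-bromodecyl ether | BrCCCCCCCCCCOCc1ccccc1 | intermediate
9 | [10-(benzyloxy)decyl]magnesium bromide | Br[Mg]CCCCCCCCCCOCc1ccccc1 | intermediate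
10 | bromomagnesium (R)-13-(benzyloxy)-1-[3-(benzyloxy)-5-methoxyphenyl]tridecan-2-olate | COc1cc(OCc2ccccc2)cc(C[C@@H](CCCCCCCCCCCOCc2ccccc2)O[Mg]Br)c1 | intermediate
11 | (R)-13-(benzyloxy)-1-[3-(benzyloxy)-5-methoxyphenyl]tridecan-2-yl acetate | COc1cc(OCc2ccccc2)cc(C[C@@H](CCCCCCCCCCCOCc2ccccc2)OC(C)=O)c1 | intermediate
12 | (R)-13-hydroxy-1-(3-hydroxy-5-methoxyphenyl)tridecan-2-yl acetate | COc1cc(O)cc(C[C@@H](CCCCCCCCCCCO)OC(C)=O)c1 | target

Total step count: 6. Longest linear sequence: 5 steps (steps 1, 2, 3, 5, 6); step 4 prepares the second fragment.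

Steps most likely to fail

Step 5. The Lewis-acidic magnesium halide may open the oxirane to a bromohydrin before the cuprate does, the alkyl Grignard reagent may homocouple, and the acylation in the flask may stay incomplete because excess organometallic consumes the anhydride. The fallback sets out from 6 and comes back at 12; it forms the same C3–C4 bond as an alkene by cross-metathesis.
- Epoxide 6 is homologated with dimethylsulfonium methylide (Me3S+ I−, n-BuLi, THF, −10 °C → rt) to (S)-1-[3-(benzyloxy)-5-methoxyphenyl]but-3-en-2-ol F1.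
- Ac2O/pyridine/DMAP should give (S)-1-[3-(benzyloxy)-5-methoxyphenyl]but-3-en-2-yl acetate F2.
- Cross-metathesis with an excess of undec-10-en-1-ol (C=CCCCCCCCCCO; Grubbs II, CH2Cl2, 40 °C) should give (2S,3E)-1-[3-(benzyloxy)-5-methoxyphenyl]-13-hydroxytridec-3-en-2-yl acetate F3; any Z isomer converges in the next operation.
- Homogeneous hydrogenation (H2, (Ph3P)3RhCl, benzene/EtOH), chosen to avoid allylic C–O hydrogenolysis, should give (R)-1-[3-(benzyloxy)-5-methoxyphenyl]-13-hydroxytridecan-2-yl acetate F4.
- H2, Pd/C, EtOAc then removes the aryl benzyl ether to give 12.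

Step 2. Grignard formation from the electron-rich bromide may be slow to start or give biaryl, and competing attack at the C–Cl carbon would erode the enantiomeric purity. The fallback sets out from 2 and comes back at 6.
- Stille allylation (allyltributylstannane, Pd(PPh3)4, toluene, 100 °C) should give 1-allyl-3-(benzyloxy)-5-methoxybenzene F5.
- Epoxidation (mCPBA, NaHCO3, CH2Cl2, 0 °C → rt) should give racemic 2-[3-(benzyloxy)-5-methoxybenzyl]oxirane F6.
- Hydrolytic kinetic resolution with (S,S)-(salen)Co(III)OAc and 0.55 equiv of water should, by the usual sense for alkyl-substituted oxiranes, hydrolyse the (R)-epoxide and leave (S)-epoxide 6. The catalyst enantiomer is assigned from memory of that sense and should be confirmed on the recovered epoxide.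

Step 6. The aliphatic benzyl ether may be cleaved much more slowly than the aryl one, and prolonged exposure could lead to partial ring reduction or acetyl loss. The fallback sets out from 7 and comes back at 12; the primary alcohol is carried as a silyl ether instead.
- TBSCl, imidazole, CH2Cl2 should convert 7 to [(10-bromodecyl)oxy](tert-butyl)dimethylsilane F7.
- Its Grignard reagent {10-[(tert-butyldimethylsilyl)oxy]decyl}magnesium bromide F8 should open 6 under the conditions of step 5 to bromomagnesium (R)-1-[3-(benzyloxy)-5-methoxyphenyl]-13-[(tert-butyldimethylsilyl)oxy]tridecan-2-olate F9.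
- Acetylation in the flask should give (R)-1-[3-(benzyloxy)-5-methoxyphenyl]-13-[(tert-butyldimethylsilyl)oxy]tridecan-2-yl acetate F10.
- Short hydrogenolysis of the aryl benzyl ether alone (H2, Pd/C, EtOAc) should give (R)-13-[(tert-butyldimethylsilyl)oxy]-1-(3-hydroxy-5-methoxyphenyl)tridecan-2-yl acetate F11.
- HF·pyridine (THF/pyridine, 0 °C → rt) then removes the silyl group to give 12.

Further compounds
F1 | step 5 | (S)-1-[3-(benzyloxy)-5-methoxyphenyl]but-3-en-2-ol | COc1cc(OCc2ccccc2)cc(C[C@@H](C=C)O)c1
F2 | step 5 | (S)-1-[3-(benzyloxy)-5-methoxyphenyl]but-3-en-2-yl acetate | COc1cc(OCc2ccccc2)cc(C[C@@H](C=C)OC(C)=O)c1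
F3 | step 5 | (2S,3E)-1-[3-(benzyloxy)-5-methoxyphenyl]-13-hydroxytridec-3-en-2-yl acetate | COc1cc(OCc2ccccc2)cc(C[C@@H](/C=C/CCCCCCCCCO)OC(C)=O)c1
F4 | step 5 | (R)-1-[3-(benzyloxy)-5-methoxyphenyl]-13-hydroxytridecan-2-yl acetate | COc1cc(OCc2ccccc2)cc(C[C@@H](CCCCCCCCCCCO)OC(C)=O)c1
F5 | step 2 | 1-allyl-3-(benzyloxy)-5-methoxybenzene | COc1cc(OCc2ccccc2)cc(CC=C)c1
F6 | step 2 | racemic 2-[3-(benzyloxy)-5-methoxybenzyl]oxirane | COc1cc(OCc2ccccc2)cc(CC3OC3)c1
F7 | step 6 | [(10-bromodecyl)oxy](tert-butyl)dimethylsilane | CC(C)(C)[Si](C)(C)OCCCCCCCCCCBr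
F8 | step 6 | {10-[(tert-butyldimethylsilyl)oxy]decyl}magnesium bromide | CC(C)(C)[Si](C)(C)OCCCCCCCCCC[Mg]Br
F9 | step 6 | bromomagnesium (R)-1-[3-(benzyloxy)-5-methoxyphenyl]-13-[(tert-butyldimethylsilyl)oxy]tridecan-2-olate | COc1cc(OCc2ccccc2)cc(C[C@@H](CCCCCCCCCCCO[Si](C)(C)C(C)(C)C)O[Mg]Br)c1
F10 | step 6 | (R)-1-[3-(benzyloxy)-5-methoxyphenyl]-13-[(tert-butyldimethylsilyl)oxy]tridecan-2-yl acetate | COc1cc(OCc2ccccc2)cc(C[C@@H](CCCCCCCCCCCO[Si](C)(C)C(C)(C)C)OC(C)=O)c1
F11 | step 6 | (R)-13-[(tert-butyldimethylsilyl)oxy]-1-(3-hydroxy-5-methoxyphenyl)tridecan-2-yl acetate | COc1cc(O)cc(C[C@@H](CCCCCCCCCCCO[Si](C)(C)C(C)(C)C)OC(C)=O)c1
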